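**Plan**

Labels: oxane O1, C2 (acrylic acid arm), C3, C4, C5 (side chain), C6; side chain C1′–C13′ counted from the ring.
Retrosynthesis, in order: the acid goes back to the C2-arm allylic alcohol; C5′–C6′ is cut (geranyl phenyl sulfone plus a C5′ allylic tosylate); O1–C6 of the oxane is cut; then both carbinol–C(=CH2) bonds are cut, leading to 4-(tosyloxymethyl)heptanedial from ozonised cyclohept-4-enylmethyl tosylate.
Enabling feature: C5 bears C6H2–O1 and two arms of the same constitution and configuration, C4–C3–C2(R)(O1)–C(=CH2)–C and C1′–C2′–C3′(R)(OH)–C4′(=CH2)–C5′, so opening O1–C6 leaves a chain whose branch carbon is not a stereocentre.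
Forward: the chain grows in both directions at once, the oxane (the only ring) closes in step 6, the side-chain 1,3-diol is then singled out for the C5′–C6′ coupling, and the ring-arm alcohol is oxidised last.
Stereochemistry: C2 and C3′ (both R) come from a β-isocupreidine-catalysed double Morita–Baylis–Hillman reaction; C5 (S) comes from the choice between the two diastereotopic carbinol oxygens in a diequatorial chair closure; 7′E comes from geranyl bromide.

Key step: step 6

Remark: β-isocupreidine is taken to give the R carbinol at both termini of the unbranched dialdehyde 5, in line with its behaviour towards simple aliphatic aldehydes.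

**Route**

Step 1
Reactants: 1 cyclohept-4-ene-1-carboxylic acid
Product: 2 (cyclohept-4-en-1-yl)methanol
Conditions: LiAlH4, THF, 0 °C → rt; aqueous work-up
Reagents that add atoms: none
Why: Hydride reduction of the carboxylic acid gives the primary alcohol and leaves the isolated ring alkene untouched.

Step 2
Reactants: 2 (cyclohept-4-en-1-yl)methanol
Product: 3 (cyclohept-4-en-1-yl)methyl 4-methylbenzenesulfonate
Conditions: TsCl, Et3N, DMAP (cat.), CH2Cl2, 0 °C → rt
Reagents that add atoms: 4-methylbenzenesulfonyl chloride (TsCl), Cc1ccc(cc1)S(=O)(=O)Cl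
Why: Sulfonylation of the unhindered primary alcohol installs at the outset the leaving group of the future C6, which should be inert to ozone, to the tertiary-amine catalyst at −55 °C and to DIBAL-H.

Step 3
Reactants: 3 (cyclohept-4-en-1-yl)methyl 4-methylbenzenesulfonate
Product: 5 4-[(tosyloxy)methyl]heptanedial, via secondary ozonide 4 (not isolated)
Conditions: O3, CH2Cl2, −78 °C; then PPh3, −78 °C → rt
Reagents that add atoms: ozone, [O-][O+]=O
Why: Ozonolysis with reductive work-up cleaves the symmetrical ring alkene into two identical three-carbon aldehyde arms on the carbon that becomes C5.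

Step 4
Reactants: 5 4-[(tosyloxy)methyl]heptanedial; 6 1,1,1,3,3,3-hexafluoropropan-2-yl acrylate (3 equiv)
Product: 7 bis(1,1,1,3,3,3-hexafluoropropan-2-yl) (3R,9R)-3,9-dihydroxy-2,10-dimethylidene-6-{[(4-methylbenzenesulfonyl)oxy]methyl}undecanedioate
Conditions: β-isocupreidine (20 mol%), DMF, −55 °C
Reagents that add atoms: none
Why: In this asymmetric Morita–Baylis–Hillman reaction the quinidine-derived Lewis base and the activated acrylate should add at both aldehyde termini with the same catalyst-controlled facial sense, setting both carbinols as R, while the double addition diverts most stereochemical error into R,S diastereomers that can be removed (Horeau-type amplification).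

Step 5
Reactants: 7 bis(hexafluoroisopropyl) diester
Product: 8 [(3R,9R)-1,3,9,11-tetrahydroxy-2,10-dimethylideneundecan-6-yl]methyl 4-methylbenzenesulfonate
Conditions: DIBAL-H (7 equiv), CH2Cl2, −78 °C; Rochelle salt work-up
Reagents that add atoms: none
Why: DIBAL-H reduces both activated enoates by 1,2-addition to primary allylic alcohols at a temperature where the primary tosylate survives, so the ring closure that follows is run on a substrate free of base-sensitive acrylates.

Step 6
Reactants: 8 tetraol tosylate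
Product: 9 2-[(2R,5S)-5-[(3R)-3-hydroxy-4-(hydroxymethyl)pent-4-en-1-yl]oxan-2-yl]prop-2-en-1-ol
Conditions: KOt-Bu (1.1 equiv), THF (0.01 M), −40 → 0 °C
Reagents that add atoms: none
Why: tert-Butoxide forms the alkoxides of 8 reversibly and one secondary allylic alkoxide displaces the primary tosylate intramolecularly by SN2, making the O1–C6 bond; the closest known reactions are Williamson oxane closures of 5-hydroxyalkyl sulfonates and diastereotopic-group-selective cyclisations of pseudo-C2-symmetric diols. The oxane closes in the 6-exo-tet mode. The only new stereocentre is C5, which becomes stereogenic once one of its two identical R-configured arms is part of the ring; it is controlled by a chair-like transition state with the alkenyl group at C2 and the remaining arm at C5 both equatorial, which gives the 2,5-trans ring (2R,5S), whereas closure through the other oxygen must place that arm axial and gives the cis isomer. C2 and C3′ are not involved and keep the R configuration from step 4. The step needs selectivity between the two diastereotopic secondary oxygens, which rests on this moderate chair preference helped by the low temperature (the cis-oxane is to be removed by chromatography here or after step 8), and selectivity against the primary allylic oxygens, which could only close eight-membered rings, while high dilution suppresses intermolecular etherification.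

Step 7
Reactants: 9 triol oxane
Product: 11 (3R)-3-hydroxy-5-[(3S,6R)-6-(3-hydroxyprop-1-en-2-yl)oxan-3-yl]-2-methylidenepentyl 4-methylbenzenesulfonate, via dibutylstannylene acetal 10 (not isolated)
Conditions: Bu2SnO (1.05 equiv), toluene, reflux (−H2O); then TsCl (1.05 equiv), CH2Cl2, 0 °C → rt
Reagents that add atoms: 4-methylbenzenesulfonyl chloride (TsCl), Cc1ccc(cc1)S(=O)(=O)Cl
Why: The stannylene acetal can form only at the side-chain 1,3-diol and activates its primary oxygen, so tosyl chloride without amine base should sulfonylate C5′–O and spare the isolated ring-arm hydroxyl (tin-acetal-directed regioselective sulfonylation).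

Step 8
Reactants: 11 allylic tosylate diol
Product: 12 (3R)-3-[(tert-butyldimethylsilyl)oxy]-5-[(3R,6R)-6-{3-[(tert-butyldimethylsilyl)oxy]prop-1-en-2-yl}oxan-3-yl]-2-methylidenepentyl 4-methylbenzenesulfonate
Conditions: TBSOTf (2.5 equiv), 2,6-lutidine, CH2Cl2, −78 °C
Reagents that add atoms: tert-butyldimethylsilyl trifluoromethanesulfonate (TBSOTf), CC(C)(C)[Si](C)(C)OS(=O)(=O)C(F)(F)F
Why: A silyl triflate with a hindered, non-nucleophilic base silylates the primary and the secondary allylic hydroxyl at low temperature without displacing the allylic tosylate.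

Step 9
Reactants: 13 geranyl bromide
Product: 14 {[(2E)-3,7-dimethylocta-2,6-dien-1-yl]sulfonyl}benzene (geranyl phenyl sulfone)
Conditions: PhSO2Na, DMF, rt
Reagents that add atoms: sodium benzenesulfinate, [Na+].[O-]S(=O)c1ccccc1
Why: S-Alkylation of the sulfinate by the primary allylic bromide (SN2) gives the allyl sulfone with the 2E alkene unchanged.

Step 10
Reactants: 14 geranyl phenyl sulfone (1.2 equiv); 12 bis-silyl allylic tosylate
Product: 16 (2R,5R)-5-[(3R,7E)-6-(benzenesulfonyl)-3-[(tert-butyldimethylsilyl)oxy]-8,12-dimethyl-4-methylidenetrideca-7,11-dien-1-yl]-2-{3-[(tert-butyldimethylsilyl)oxy]prop-1-en-2-yl}oxane (both C6′ epimers), via lithiated geranyl phenyl sulfone 15 (not isolated)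
Conditions: n-BuLi, THF, −78 °C; then 12, −78 → −40 °C
Reagents that add atoms: none
Why: The sulfonyl-stabilised allyl anion alkylates only at its α-carbon (allyl sulfone alkylation) and SN2 or SN2′ attack on the 2-substituted allyl tosylate leads to the same constitution, so the C5′–C6′ bond forms without regiochemical ambiguity.

Step 11
Reactants: 16 coupled sulfone
Product: 17 (2R,5R)-2-{3-[(tert-butyldimethylsilyl)oxy]prop-1-en-2-yl}-5-[(3R,7E)-3-[(tert-butyldimethylsilyl)oxy]-8,12-dimethyl-4-methylidenetrideca-7,11-dien-1-yl]oxane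
Conditions: PdCl2(dppp) (5 mol%), LiEt3BH (3 equiv), THF, 0 °C
Reagents that add atoms: none
Why: Pd(0) ionises the allylic sulfone to a π-allyl complex that hydride attacks at the less substituted terminus C6′, so the trisubstituted 7′E alkene should keep its position and geometry (Pd-catalysed reductive desulfonylation), while silyl ethers and allylic ethers are not ionised.

Step 12
Reactants: 17 bis-silyl ether
Product: 18 2-[(2R,5S)-5-[(3R,7E)-3-hydroxy-8,12-dimethyl-4-methylidenetrideca-7,11-dien-1-yl]oxan-2-yl]prop-2-en-1-ol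
Conditions: TBAF, THF, 0 °C → rt
Reagents that add atoms: none
Why: Fluoride cleaves both silyl ethers and nothing else in 17 is sensitive to fluoride or mild base.

Step 13
Reactants: 18 diol
Product: 19 2-[(2R,5S)-5-[(3R,7E)-3-hydroxy-8,12-dimethyl-4-methylidenetrideca-7,11-dien-1-yl]oxan-2-yl]prop-2-enal
Conditions: [Cu(MeCN)4]OTf (5 mol%), 2,2′-bipyridine (5 mol%), TEMPO (5 mol%), N-methylimidazole (10 mol%), air, MeCN, rt
Reagents that add atoms: none
Why: The Cu(I)/TEMPO aerobic oxidation converts unhindered primary (here allylic) alcohols to aldehydes and is essentially unreactive towards the hindered secondary allylic carbinol at C3′ and towards the alkenes.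

Step 14
Reactants: 19 enal
Product: 20 2-[(2R,5S)-5-[(3R,7E)-3-hydroxy-8,12-dimethyl-4-methylidenetrideca-7,11-dien-1-yl]oxan-2-yl]prop-2-enoic acid (CNP0197923.2)
Conditions: NaClO2, NaH2PO4, 2-methyl-2-butene (excess), t-BuOH/H2O, 0 °C → rt
Reagents that add atoms: sodium chlorite, [Na+].[O-]Cl=O
Why: Pinnick oxidation converts the 2-substituted enal into the acrylic acid, with the excess 2-methyl-2-butene intercepting hypochlorite before it can reach the trisubstituted alkenes or the free carbinol.

**Compound list**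

1 | cyclohept-4-ene-1-carboxylic acid | OC(=O)C1CCC=CCC1 | starting material
2 | (cyclohept-4-en-1-yl)methanol | OCC1CCC=CCC1 | intermediate
3 | (cyclohept-4-en-1-yl)methyl 4-methylbenzenesulfonate | Cc1ccc(cc1)S(=O)(=O)OCC1CCC=CCC1 | intermediate
4 | (8,9,10-trioxabicyclo[5.2.1]decan-4-yl)methyl 4-methylbenzenesulfonate (secondary ozonide of 3, stereoisomer mixture, formed in situ) | Cc1ccc(cc1)S(=O)(=O)OCC1CCC2OOC(CC1)O2 | intermediate
5 | 4-[(tosyloxy)methyl]heptanedial [2-(3-oxopropyl)-5-oxopentyl 4-methylbenzenesulfonate] | O=CCCC(COS(=O)(=O)c1ccc(C)cc1)CCC=O | intermediate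
6 | 1,1,1,3,3,3-hexafluoropropan-2-yl acrylate | C=CC(=O)OC(C(F)(F)F)C(F)(F)F | starting material
7 | bis(1,1,1,3,3,3-hexafluoropropan-2-yl) (3R,9R)-3,9-dihydroxy-2,10-dimethylidene-6-{[(4-methylbenzenesulfonyl)oxy]methyl}undecanedioate | C=C(C(=O)OC(C(F)(F)F)C(F)(F)F)[C@H](O)CCC(COS(=O)(=O)c1ccc(C)cc1)CC[C@H](C(=C)C(=O)OC(C(F)(F)F)C(F)(F)F)O | intermediate
8 | [(3R,9R)-1,3,9,11-tetrahydroxy-2,10-dimethylideneundecan-6-yl]methyl 4-methylbenzenesulfonate (C6 not stereogenic) | C=C(CO)[C@H](O)CCC(COS(=O)(=O)c1ccc(C)cc1)CC[C@H](C(=C)CO)O | intermediate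
9 | 2-[(2R,5S)-5-[(3R)-3-hydroxy-4-(hydroxymethyl)pent-4-en-1-yl]oxan-2-yl]prop-2-en-1-ol (2,5-trans oxane) | C=C(CO)[C@H](O)CC[C@H]1CC[C@H](C(=C)CO)OC1 | intermediate
10 | 2-[(2R,5R)-5-{2-[(4R)-2,2-dibutyl-5-methylidene-1,3,2-dioxastanninan-4-yl]ethyl}oxan-2-yl]prop-2-en-1-ol (stannylene acetal of 9, same spatial configuration, formed in situ) | C=C1CO[Sn](CCCC)(CCCC)O[C@@H]1CC[C@H]2CC[C@H](C(=C)CO)OC2 | intermediate
11 | (3R)-3-hydroxy-5-[(3S,6R)-6-(3-hydroxyprop-1-en-2-yl)oxan-3-yl]-2-methylidenepentyl 4-methylbenzenesulfonate | C=C(COS(=O)(=O)c1ccc(C)cc1)[C@H](O)CC[C@H]1CC[C@H](C(=C)CO)OC1 | intermediate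
12 | (3R)-3-[(tert-butyldimethylsilyl)oxy]-5-[(3R,6R)-6-{3-[(tert-butyldimethylsilyl)oxy]prop-1-en-2-yl}oxan-3-yl]-2-methylidenepentyl 4-methylbenzenesulfonate (same spatial configuration as 11; descriptor at the ring carbon changes with O-silylation) | C=C(COS(=O)(=O)c1ccc(C)cc1)[C@H](O[Si](C)(C)C(C)(C)C)CC[C@H]1CC[C@H](C(=C)CO[Si](C)(C)C(C)(C)C)OC1 | intermediate
13 | geranyl bromide [(2E)-1-bromo-3,7-dimethylocta-2,6-diene] | CC(C)=CCC/C(C)=C/CBr | starting material
14 | {[(2E)-3,7-dimethylocta-2,6-dien-1-yl]sulfonyl}benzene (geranyl phenyl sulfone) | CC(C)=CCC/C(C)=C/CS(=O)(=O)c1ccccc1 | intermediate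
15 | α-lithio geranyl phenyl sulfone (formed in situ) | CC(C)=CCC/C(C)=C/C([Li])S(=O)(=O)c1ccccc1 | intermediate
16 | (2R,5R)-5-[(3R,7E)-6-(benzenesulfonyl)-3-[(tert-butyldimethylsilyl)oxy]-8,12-dimethyl-4-methylidenetrideca-7,11-dien-1-yl]-2-{3-[(tert-butyldimethylsilyl)oxy]prop-1-en-2-yl}oxane (both epimers at C6′) | C=C(CC(S(=O)(=O)c1ccccc1)/C=C(\C)CCC=C(C)C)[C@H](O[Si](C)(C)C(C)(C)C)CC[C@H]1CC[C@H](C(=C)CO[Si](C)(C)C(C)(C)C)OC1 | intermediate
17 | (2R,5R)-2-{3-[(tert-butyldimethylsilyl)oxy]prop-1-en-2-yl}-5-[(3R,7E)-3-[(tert-butyldimethylsilyl)oxy]-8,12-dimethyl-4-methylidenetrideca-7,11-dien-1-yl]oxane | C=C(CC/C=C(\C)CCC=C(C)C)[C@H](O[Si](C)(C)C(C)(C)C)CC[C@H]1CC[C@H](C(=C)CO[Si](C)(C)C(C)(C)C)OC1 | intermediate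
18 | 2-[(2R,5S)-5-[(3R,7E)-3-hydroxy-8,12-dimethyl-4-methylidenetrideca-7,11-dien-1-yl]oxan-2-yl]prop-2-en-1-ol | C=C(CC/C=C(\C)CCC=C(C)C)[C@H](O)CC[C@H]1CC[C@H](C(=C)CO)OC1 | intermediate
19 | 2-[(2R,5S)-5-[(3R,7E)-3-hydroxy-8,12-dimethyl-4-methylidenetrideca-7,11-dien-1-yl]oxan-2-yl]prop-2-enal | C=C(CC/C=C(\C)CCC=C(C)C)[C@H](O)CC[C@H]1CC[C@H](C(=C)C=O)OC1 | intermediate
20 | 2-[(2R,5S)-5-[(3R,7E)-3-hydroxy-8,12-dimethyl-4-methylidenetrideca-7,11-dien-1-yl]oxan-2-yl]prop-2-enoic acid | C=C(CC/C=C(\C)CCC=C(C)C)[C@H](O)CC[C@H]1CC[C@H](C(=C)C(=O)O)OC1 | target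

**Step count and risks**

Total steps: 14. Longest linear sequence: 13 steps (steps 1–8 and 10–14, from acid 1); step 9 is a one-step branch.

Most likely to fail:

Step 6. The chair preference between closure through the two diastereotopic oxygens may be too small at the alcohol oxidation level, and the polar cis and trans triols may be hard to part. The fallback moves the ring closure to the diester level. From 7, methanolysis (MeOH, Et3N, 0 °C → rt) would give the dimethyl diester F1. Sodium hydride in THF (0 °C, high dilution) should then close the oxane through the less basic, more hindered Morita–Baylis–Hillman alkoxide, for which a tighter transition state is expected, to give the trans-oxane bis-acrylate F2. Its cis isomer is a non-polar diester and should be easier to separate. DIBAL-H reduction of F2 (CH2Cl2, −78 °C) returns to 9.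

Step 4. The second Morita–Baylis–Hillman addition may stall, the intermediate may be diverted into dioxanones by a second aldehyde, or the facial control may be lower than expected. The fallback sets the two carbinols by reagent-controlled reduction. From 5, a double Nozaki–Hiyama–Kishi coupling with 2-bromo-3-[(tert-butyldimethylsilyl)oxy]prop-1-ene (CrCl2, NiCl2 cat., DMF) would give the bis(allylic alcohol) F3 as a stereoisomer mixture. Dess–Martin oxidation gives the bis(α-methylene ketone) F4. Corey–Bakshi–Shibata reduction with the (S)-methyl oxazaborolidine and catecholborane (toluene, −78 °C), the branched alkenyl group acting as the large substituent, should give the (3R,9R)-diol F5. HF·pyridine in THF then removes both primary silyl ethers without touching the tosylate and returns to 8.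

Step 7. The tin-directed sulfonylation may not be clean: the isolated ring-arm primary hydroxyl may be tosylated as well, or the stannylene may react at its secondary oxygen. The fallback differentiates the hydroxyls by protecting groups. From 9, 2,2-dimethoxypropane with PPTS gives the acetonide F6, since only the side-chain 1,3-diol can form the dioxane. TBSCl and imidazole give its ring-arm silyl ether F7. Brief methanolysis (PPTS, MeOH, 0 °C), under which the six-membered acetonide should cleave faster than the primary silyl ether, gives the mono-silyl diol F8. Primary-selective tosylation (TsCl, Et3N, Me3N·HCl cat., CH2Cl2, −20 °C), now without a competing primary hydroxyl, gives the hydroxy tosylate F9. TBSOTf and 2,6-lutidine return to 12.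

**Further compounds**

F1 | step 6 | dimethyl (3R,9R)-3,9-dihydroxy-2,10-dimethylidene-6-{[(4-methylbenzenesulfonyl)oxy]methyl}undecanedioate | C=C(C(=O)OC)[C@H](O)CCC(COS(=O)(=O)c1ccc(C)cc1)CC[C@H](C(=C)C(=O)OC)O
F2 | step 6 | methyl 2-[(2R,5S)-5-[(3R)-3-hydroxy-4-(methoxycarbonyl)pent-4-en-1-yl]oxan-2-yl]prop-2-enoate | C=C(C(=O)OC)[C@H](O)CC[C@H]1CC[C@H](C(=C)C(=O)OC)OC1
F3 | step 4 | {1,11-bis[(tert-butyldimethylsilyl)oxy]-3,9-dihydroxy-2,10-dimethylideneundecan-6-yl}methyl 4-methylbenzenesulfonate (mixture of C3/C9 stereoisomers) | C=C(CO[Si](C)(C)C(C)(C)C)C(O)CCC(COS(=O)(=O)c1ccc(C)cc1)CCC(O)C(=C)CO[Si](C)(C)C(C)(C)C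
F4 | step 4 | {1,11-bis[(tert-butyldimethylsilyl)oxy]-2,10-dimethylidene-3,9-dioxoundecan-6-yl}methyl 4-methylbenzenesulfonate | C=C(CO[Si](C)(C)C(C)(C)C)C(=O)CCC(COS(=O)(=O)c1ccc(C)cc1)CCC(=O)C(=C)CO[Si](C)(C)C(C)(C)C
F5 | step 4 | {(3R,9R)-1,11-bis[(tert-butyldimethylsilyl)oxy]-3,9-dihydroxy-2,10-dimethylideneundecan-6-yl}methyl 4-methylbenzenesulfonate | C=C(CO[Si](C)(C)C(C)(C)C)[C@H](O)CCC(COS(=O)(=O)c1ccc(C)cc1)CC[C@H](C(=C)CO[Si](C)(C)C(C)(C)C)O
F6 | step 7 | 2-[(2R,5R)-5-{2-[(4R)-2,2-dimethyl-5-methylidene-1,3-dioxan-4-yl]ethyl}oxan-2-yl]prop-2-en-1-ol (acetonide of 9, same spatial configuration) | C=C1COC(C)(C)O[C@@H]1CC[C@H]2CC[C@H](C(=C)CO)OC2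
F7 | step 7 | tert-butyl({2-[(2R,5R)-5-{2-[(4R)-2,2-dimethyl-5-methylidene-1,3-dioxan-4-yl]ethyl}oxan-2-yl]prop-2-en-1-yl}oxy)dimethylsilane | C=C1COC(C)(C)O[C@@H]1CC[C@H]2CC[C@H](C(=C)CO[Si](C)(C)C(C)(C)C)OC2
F8 | step 7 | (3R)-5-[(3S,6R)-6-{3-[(tert-butyldimethylsilyl)oxy]prop-1-en-2-yl}oxan-3-yl]-2-methylidenepentane-1,3-diol | C=C(CO)[C@H](O)CC[C@H]1CC[C@H](C(=C)CO[Si](C)(C)C(C)(C)C)OC1
F9 | step 7 | (3R)-5-[(3S,6R)-6-{3-[(tert-butyldimethylsilyl)oxy]prop-1-en-2-yl}oxan-3-yl]-3-hydroxy-2-methylidenepentyl 4-methylbenzenesulfonate | C=C(COS(=O)(=O)c1ccc(C)cc1)[C@H](O)CC[C@H]1CC[C@H](C(=C)CO[Si](C)(C)C(C)(C)C)OC1
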